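# Total synthesis proposal for CNP0265335.3

**Plan**

- **Cuts (germacrane numbering).** First the two acyl C–O bonds at O3 and O8 and the C1–C10 oxirane; then C13, the lactone C12–O6 bond and the C7–C11 bond; then C8–C9 of the ten-membered ring with C1–C6 re-formed (retro oxy-Cope) to a carvone-derived cyclohexenol; finally C6–C7, back to an enone and a two-carbon alkoxyacetylide.
- **Forward order.** The six-membered ring of (R)-carvone is oxidized to a 4-silyloxy-isopiperitenone and expanded by four carbons to the cyclodecadienone. The γ-lactone is then built on C6/C7, the two separately made acids are attached, and the C1–C10 oxirane is closed last.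
- **Enabling feature.** The Z C4=C5 alkene beside oxygenated C6, the E C1=C10 unit and the oxygenated C8 of the ten-membered ring are what a cyclohexene (ring atoms C1–C6) leaves after a [3,3] shift, if it carries a 2-alkoxyvinyl group on the carbinol carbon C6 and an isopropenyl group on C1.
- **Stereochemistry.** C3 comes from Luche reduction and Mitsunobu inversion relative to the carvone center. That center is relayed through a chair transition state into C8 and the E alkene. C7 (alkylation), C6 (hydride) and C1/C10 (peracid) are set on the ten-membered ring from its periphery. The acyl stereocenters come from tartrate-controlled epoxidation and BINAP–Ru hydrogenation in the tiglic acid series.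

Key step: step 9

Remark: ten-membered compounds are named on the germacrane skeleton (ring C1–C10, C14 on C10, C15 on C4, C11–C13 on C7; H-7 is α, O3 and O8 are β). TBS = tert-butyldimethylsilyl, PMB = 4-methoxybenzyl. The Mannich base 22 is assumed to be carried on as a mixture at C11, a center that disappears in the following step.

## Route

Step 1
Reactants: 1 (R)-(−)-carvone
Product: 2 (1R,5R)-cis-carveol
Conditions: NaBH4, CeCl3·7H2O, MeOH, 0 °C
Reagents that add atoms: none
Why: Luche reduction: the CeCl3-activated carbonyl takes hydride 1,2 and axially, on the face away from the equatorial isopropenyl group, so the new (1R) carbinol is cis to it and the enone C=C is untouched.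

Step 2
Reactants: 2 (1R,5R)-cis-carveol
Product: 3 (1S,5R)-trans-carveyl 4-nitrobenzoate
Conditions: 4-nitrobenzoic acid, PPh3, DIAD, THF, 0 °C → rt
Reagents that add atoms: 4-nitrobenzoic acid, OC(=O)c1ccc(cc1)[N+](=O)[O-]
Why: Mitsunobu esterification: the alkoxyphosphonium ion of the allylic alcohol is displaced by 4-nitrobenzoate in an SN2 sense, inverting C1 to (1S) and placing the ester trans to the isopropenyl group.

Step 3
Reactants: 3 (1S,5R)-trans-carveyl 4-nitrobenzoate
Product: 4 (1S,5R)-trans-carveol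
Conditions: K2CO3 (cat.), MeOH, rt
Reagents that add atoms: none
Why: Base-catalysed transesterification (methanolysis) of the activated aryl ester frees the trans alcohol without breaking a bond to the stereocenter.

Step 4
Reactants: 4 (1S,5R)-trans-carveol
Product: 5 (1S,5R)-trans-carveol TBS ether
Conditions: TBSCl, imidazole, DMF, rt
Reagents that add atoms: tert-butyldimethylsilyl chloride, CC(C)(C)[Si](C)(C)Cl
Why: Imidazole-promoted silylation of a secondary alcohol; the TBS ether is chosen because it should survive the organolithium, hydride, KH, enolate and DDQ steps and can be removed at the end with buffered fluoride.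

Step 5
Reactants: 5 (1S,5R)-trans-carveol TBS ether
Product: 6 (4S,6R)-4-(TBS-oxy)-3-methyl-6-(prop-1-en-2-yl)cyclohex-2-en-1-one
Conditions: CrO3, 3,5-dimethylpyrazole, CH2Cl2, −20 °C
Reagents that add atoms: CrO3, O=[Cr](=O)=O
Why: Allylic oxidation with the CrO3·3,5-dimethylpyrazole complex converts the one ring methylene allylic to the trisubstituted alkene into the enone carbonyl; the other allylic ring position is blocked by the silyloxy group and no stereocenter is involved.

Step 6
Reactants: 7 trichloroethylene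
Product: 8 PMB (E)-1,2-dichlorovinyl ether
Conditions: 4-methoxybenzyl alcohol, KH, THF, 0 °C; then 7, −50 °C → rt
Reagents that add atoms: 4-methoxybenzyl alcohol, COc1ccc(CO)cc1
Why: Elimination–addition: the alkoxide dehydrochlorinates trichloroethylene to dichloroacetylene and adds to it in anti fashion, the established entry to (E)-1,2-dichlorovinyl ethers.

Step 7
Reactants: 8 PMB (E)-1,2-dichlorovinyl ether; 6 (4S,6R)-4-(TBS-oxy)-3-methyl-6-(prop-1-en-2-yl)cyclohex-2-en-1-one
Product: 11 (1R,4S,6R)-4-(TBS-oxy)-1-[(PMB-oxy)ethynyl]-3-methyl-6-(prop-1-en-2-yl)cyclohex-2-en-1-ol, via 1-chloro-2-(PMB-oxy)ethyne 9 (not isolated), via lithium (PMB-oxy)ethynide 10 (not isolated)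
Conditions: 8, n-BuLi (2 equiv), THF, −78 → −40 °C; then 6 precomplexed with anhydrous CeCl3, THF, −78 °C; H2O quench; product used without delay
Reagents that add atoms: none
Why: n-BuLi turns 8 by dehydrochlorination and chlorine–lithium exchange into the alkoxyacetylide 10 (known ynol ether anion chemistry), which undergoes 1,2-addition to the CeCl3-activated enone on the face opposite the adjacent isopropenyl group, so that the new (1R) carbinol carries the two future diene arms trans.

Step 8
Reactants: 11 (1R,4S,6R)-4-(TBS-oxy)-1-[(PMB-oxy)ethynyl]-3-methyl-6-(prop-1-en-2-yl)cyclohex-2-en-1-ol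
Product: 12 (1R,4S,6R)-4-(TBS-oxy)-1-[(E)-2-(PMB-oxy)ethenyl]-3-methyl-6-(prop-1-en-2-yl)cyclohex-2-en-1-ol
Conditions: LiAlH4, THF, 0 °C → rt; aq. KNaC4H4O6 (potassium sodium tartrate) work-up, no acid
Reagents that add atoms: none
Why: Hydroxyl-directed trans-hydroalumination (LiAlH4 reduction of a propargylic alkoxide): hydride is delivered intramolecularly to the alkyne carbon next to the carbinol and the C–Al bond is protonated with retention, giving only the E enol ether.

Step 9
Reactants: 12 (1R,4S,6R)-4-(TBS-oxy)-1-[(E)-2-(PMB-oxy)ethenyl]-3-methyl-6-(prop-1-en-2-yl)cyclohex-2-en-1-ol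
Product: 15 3β-(TBS-oxy)-8β-(PMB-oxy)-11,12,13-trinorgermacra-1(10)E,4Z-dien-6-one, via potassium alkoxide 13 (not isolated), via potassium enolate 14 (not isolated)
Conditions: KH, 18-crown-6, THF, 0 → 25 °C; then AcOH, THF, −78 °C
Reagents that add atoms: none
Why: KH with 18-crown-6 gives the dissociated potassium alkoxide 13, in which the C1–C6 bond is weakened, and the 1,5-diene C8=C7–C6–C1–C10=C9 undergoes a suprafacial [3,3] sigmatropic shift that breaks C1–C6 and forms C8–C9, delivering enolate 14, which is protonated at C7 in the cold. The closest known reaction type is the anionic oxy-Cope ring expansion of trans-1,2-dialkenylcyclohexanols and of 6-alkenyl-1-vinylcyclohex-2-en-1-ols to cyclodecadienones. The ten-membered carbocycle is not closed end to end: it arises by four-atom ring expansion of the cyclohexene, the new σ bond being made inside a six-centre chair array fused trans to the half-chair ring. C8 is the only new stereocenter and is controlled by chirality transfer from the carvone-derived C1 (which, like C6, becomes sp2): with the two alkenyl groups trans-diequatorial the chair places C2 and, because the enol ether is E, the C8 alkoxy group equatorial, which gives (8R) and the E C1=C10 alkene, while the ring alkene is carried over as the Z C4=C5 enone. The step needs chair over boat and an enolate that keeps its β-alkoxy group: the gauche trans-diequatorial diene and the E enol ether secure the first, and the equatorial C8–O bond, which lies in the nodal plane of the enolate, together with the cold acid quench, the second.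

Step 10
Reactants: 15 3β-(TBS-oxy)-8β-(PMB-oxy)-11,12,13-trinorgermacra-1(10)E,4Z-dien-6-one; 16 methyl bromoacetate
Product: 18 methyl 3β-(TBS-oxy)-8β-(PMB-oxy)-6-oxo-13-norgermacra-1(10)E,4Z-dien-12-oate (7R; H-7α), via lithium enolate 17 (not isolated)
Conditions: LiN(iPr)2 (commercial solution), THF, −78 °C; then 16, −78 → −45 °C (no polar cosolvent)
Reagents that add atoms: none
Why: Enolate alkylation: kinetic α′-deprotonation gives the cross-conjugated lithium enolate 17, in which lithium bridges the enolate oxygen and the C8 ether oxygen and so holds the C8–O bond close to the enolate plane (unsuited to E1cB loss); the bromoacetate should then attack C7 from the outer face of the ring, anti to ring carbon C9, which gives (7R) with H-7 and H-8 cis.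

Step 11
Reactants: 18 methyl 3β-(TBS-oxy)-8β-(PMB-oxy)-6-oxo-13-norgermacra-1(10)E,4Z-dien-12-oate
Product: 20 3β-(TBS-oxy)-8β-(PMB-oxy)-13-norgermacra-1(10)E,4Z-dien-12,6α-olide, via hydroxy ester 19 (not isolated)
Conditions: NaBH4, CeCl3·7H2O, MeOH, −78 → −40 °C; then pyridinium p-toluenesulfonate (cat.), toluene, 45 °C
Reagents that add atoms: none
Why: Luche conditions give clean 1,2-reduction of the cross-conjugated enone; hydride should enter C6 from outside the ring, in the conformer that keeps the C6=O and C8–O dipoles opposed, so that the 6α (6R) alcohol 19 results, and mild acid then closes it onto the ester (5-exo-trig acyl substitution) to the trans-fused γ-lactone.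

Step 12
Reactants: 20 3β-(TBS-oxy)-8β-(PMB-oxy)-13-norgermacra-1(10)E,4Z-dien-12,6α-olide
Product: 22 13-(dimethylamino)-3β-(TBS-oxy)-8β-(PMB-oxy)germacra-1(10)E,4Z-dien-12,6α-olide, via lithium lactone enolate 21 (not isolated)
Conditions: LiN(iPr)2, THF, −78 °C; then dimethylmethyleneiminium iodide, −78 °C → rt
Reagents that add atoms: dimethylmethyleneiminium iodide, C=[N+](C)C.[I-]
Why: Mannich reaction of a preformed lactone enolate: enolate 21 attacks the iminium carbon and adds C13; the new C11 center is of no consequence because it becomes sp2 in the next step, and C7 carries no leaving group that the enolate could expel.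

Step 13
Reactants: 22 13-(dimethylamino)-3β-(TBS-oxy)-8β-(PMB-oxy)germacra-1(10)E,4Z-dien-12,6α-olide
Product: 24 3β-(TBS-oxy)-8β-(PMB-oxy)germacra-1(10)E,4Z,11(13)-trien-12,6α-olide, via trimethylammonium iodide 23 (not isolated)
Conditions: MeI, MeOH, rt; then aq. NaHCO3, CH2Cl2, rt
Reagents that add atoms: none
Why: N-Methylation to the quaternary salt 23 and bicarbonate-induced E1cB (Hofmann-type) elimination of trimethylamine unmask the α-methylene lactone, the standard end of the aminomethylation route.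

Step 14
Reactants: 24 3β-(TBS-oxy)-8β-(PMB-oxy)germacra-1(10)E,4Z,11(13)-trien-12,6α-olide
Product: 25 8β-hydroxy-3β-(TBS-oxy)germacra-1(10)E,4Z,11(13)-trien-12,6α-olide
Conditions: DDQ, CH2Cl2/pH 7 phosphate buffer, 0 °C → rt
Reagents that add atoms: none
Why: Oxidative PMB ether cleavage: DDQ abstracts hydride from the electron-rich benzylic position and water hydrolyses the oxocarbenium ion, leaving the silyl ether, the alkenes and the α-methylene lactone untouched.

Step 15
Reactants: 26 tiglic acid
Product: 27 tiglyl alcohol [(E)-2-methylbut-2-en-1-ol]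
Conditions: LiAlH4, Et2O, 0 °C → rt
Reagents that add atoms: none
Why: Hydride reduction (LiAlH4) of the conjugated acid stops at the allylic alcohol and leaves the E alkene geometry unchanged.

Step 16
Reactants: 27 tiglyl alcohol
Product: 28 (2S,3S)-2,3-epoxy-2-methylbutan-1-ol
Conditions: Ti(OiPr)4 (cat.), L-(+)-diethyl tartrate (cat.), t-BuOOH, 4 Å molecular sieves, CH2Cl2, −20 °C
Reagents that add atoms: tert-butyl hydroperoxide, CC(C)(C)OO
Why: Katsuki–Sharpless asymmetric epoxidation: the titanium tartrate complex made with L-(+)-diethyl tartrate delivers the peroxide oxygen to the enantioface of the E allylic alcohol that gives the (2S,3S) oxirane, and the E geometry fixes the two methyl groups cis.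

Step 17
Reactants: 28 (2S,3S)-2,3-epoxy-2-methylbutan-1-ol
Product: 29 (2R,3S)-2,3-epoxy-2-methylbutanoic acid
Conditions: RuCl3·xH2O (cat.), NaIO4, MeCN/EtOAc/H2O, 0 °C → rt; acid kept cold and used promptly
Reagents that add atoms: water, O
Why: RuO4 generated catalytically (RuCl3/NaIO4) oxidizes primary 2,3-epoxy alcohols to glycidic acids without opening the oxirane; the descriptor at C2 changes to (R) only because the carboxyl group outranks C3.

Step 18
Reactants: 25 8β-hydroxy-3β-(TBS-oxy)germacra-1(10)E,4Z,11(13)-trien-12,6α-olide; 29 (2R,3S)-2,3-epoxy-2-methylbutanoic acid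
Product: 31 8β-[(2R,3S)-2,3-epoxy-2-methylbutanoyloxy]-3β-(TBS-oxy)germacra-1(10)E,4Z,11(13)-trien-12,6α-olide, via mixed anhydride 30 (not isolated)
Conditions: 29, 2,4,6-trichlorobenzoyl chloride, Et3N, THF, 0 °C → rt; then 25, DMAP, toluene, rt → 40 °C
Reagents that add atoms: none
Why: Yamaguchi esterification: the mixed anhydride 30 transfers the epoxy-acyl group via its acylpyridinium ion to the hindered secondary C8 hydroxyl; the acid has no α-hydrogen, so neither of its stereocenters can epimerize.

Step 19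
Reactants: 31 8β-[(2R,3S)-2,3-epoxy-2-methylbutanoyloxy]-3β-(TBS-oxy)germacra-1(10)E,4Z,11(13)-trien-12,6α-olide
Product: 32 8β-[(2R,3S)-2,3-epoxy-2-methylbutanoyloxy]-3β-hydroxygermacra-1(10)E,4Z,11(13)-trien-12,6α-olide
Conditions: HF·pyridine, pyridine, THF, 0 °C → rt
Reagents that add atoms: none
Why: Fluoride-mediated Si–O cleavage with pyridine-buffered HF·pyridine; these conditions are routinely compatible with oxiranes, esters and α-methylene lactones.

Step 20
Reactants: 26 tiglic acid
Product: 33 (R)-2-methylbutanoic acid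
Conditions: H2 (4 atm), Ru(OAc)2[(R)-BINAP] (cat.), MeOH, rt
Reagents that add atoms: none
Why: Asymmetric hydrogenation of an α,β-unsaturated carboxylic acid on a BINAP–Ru dicarboxylate catalyst: the substrate binds as its carboxylate and the (R)-BINAP ligand, chosen as the antipode that should give the (R) acid, sets the single stereocenter.

Step 21
Reactants: 32 8β-[(2R,3S)-2,3-epoxy-2-methylbutanoyloxy]-3β-hydroxygermacra-1(10)E,4Z,11(13)-trien-12,6α-olide; 33 (R)-2-methylbutanoic acid
Product: 34 3β-[(2R)-2-methylbutanoyloxy]-8β-[(2R,3S)-2,3-epoxy-2-methylbutanoyloxy]germacra-1(10)E,4Z,11(13)-trien-12,6α-olide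
Conditions: DCC, DMAP (cat.), CH2Cl2, 0 °C → rt
Reagents that add atoms: none
Why: Steglich esterification (carbodiimide/DMAP) at low temperature acylates the allylic C3 hydroxyl through the O-acylisourea and acylpyridinium ion without passing through a ketene, so the α-stereocenter of the acid is retained.

Step 22
Reactants: 34 3β-[(2R)-2-methylbutanoyloxy]-8β-[(2R,3S)-2,3-epoxy-2-methylbutanoyloxy]germacra-1(10)E,4Z,11(13)-trien-12,6α-olide
Product: 35 CNP0265335.3 [(1R,3S,6R,7R,8R,10R)-1β,10α-epoxy-3β-[(2R)-2-methylbutanoyloxy]-8β-[(2R,3S)-2,3-epoxy-2-methylbutanoyloxy]germacra-4Z,11(13)-dien-12,6α-olide]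
Conditions: mCPBA, solid NaHCO3 (buffer), CH2Cl2, 0 °C
Reagents that add atoms: 3-chloroperoxybenzoic acid, OOC(=O)c1cccc(Cl)c1
Why: Prilezhaev epoxidation: the peracid selects the only electron-rich alkene, the strained E-trisubstituted C1=C10 bond (C4=C5 is flanked by two acyloxy-bearing carbons and the exocyclic methylene is conjugated), and should attack its outer face in the conformer with C14 on the β side, giving the trans 1β,10α (1R,10R) oxirane.

## Compound list

1 | (R)-(−)-carvone | CC1=CC[C@H](CC1=O)C(C)=C | starting material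
2 | (1R,5R)-cis-carveol (OH cis to isopropenyl) | C1C=C(C)[C@H](O)C[C@@H]1C(C)=C | intermediate
3 | (1S,5R)-trans-carveyl 4-nitrobenzoate | C1C=C(C)[C@@H](OC(=O)c2ccc(cc2)[N+](=O)[O-])C[C@@H]1C(C)=C | intermediate
4 | (1S,5R)-trans-carveol | C1C=C(C)[C@@H](O)C[C@@H]1C(C)=C | intermediate
5 | (1S,5R)-trans-carveol TBS ether | C1C=C(C)[C@@H](O[Si](C)(C)C(C)(C)C)C[C@@H]1C(C)=C | intermediate
6 | (4S,6R)-4-(TBS-oxy)-3-methyl-6-(prop-1-en-2-yl)cyclohex-2-en-1-one (silyloxy trans to isopropenyl) | O=C1C=C(C)[C@@H](O[Si](C)(C)C(C)(C)C)C[C@@H]1C(C)=C | intermediate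
7 | trichloroethylene | ClC=C(Cl)Cl | starting material
8 | PMB (E)-1,2-dichlorovinyl ether | COc1ccc(CO/C(Cl)=C\Cl)cc1 | intermediate
9 | 1-chloro-2-(PMB-oxy)ethyne | COc1ccc(COC#CCl)cc1 | intermediate (not isolated)
10 | lithium (PMB-oxy)ethynide | [Li+].[C-]#COCc1ccc(OC)cc1 | intermediate (not isolated)
11 | (1R,4S,6R)-4-(TBS-oxy)-1-[(PMB-oxy)ethynyl]-3-methyl-6-(prop-1-en-2-yl)cyclohex-2-en-1-ol (alkynyl trans to isopropenyl) | O[C@]1(C#COCc2ccc(OC)cc2)C=C(C)[C@@H](O[Si](C)(C)C(C)(C)C)C[C@@H]1C(C)=C | intermediate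
12 | (1R,4S,6R)-4-(TBS-oxy)-1-[(E)-2-(PMB-oxy)ethenyl]-3-methyl-6-(prop-1-en-2-yl)cyclohex-2-en-1-ol | O[C@]1(/C=C/OCc2ccc(OC)cc2)C=C(C)[C@@H](O[Si](C)(C)C(C)(C)C)C[C@@H]1C(C)=C | intermediate
13 | potassium alkoxide of 12 | [K+].[O-][C@]1(/C=C/OCc2ccc(OC)cc2)C=C(C)[C@@H](O[Si](C)(C)C(C)(C)C)C[C@@H]1C(C)=C | intermediate (not isolated)
14 | potassium enolate of 15 (O–K on C6, C6=C7, enolate oxygen cis to C8) | [K+].C1/C(C)=C/C[C@H](O[Si](C)(C)C(C)(C)C)/C(C)=C\C([O-])=C\[C@@H]1OCc2ccc(OC)cc2 | intermediate (not isolated)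
15 | 3β-(TBS-oxy)-8β-(PMB-oxy)-11,12,13-trinorgermacra-1(10)E,4Z-dien-6-one = (2Z,4S,6E,9R)-4-(TBS-oxy)-9-(PMB-oxy)-3,7-dimethylcyclodeca-2,6-dien-1-one | O=C1/C=C(/C)[C@@H](O[Si](C)(C)C(C)(C)C)C/C=C(\C)C[C@@H](OCc2ccc(OC)cc2)C1 | intermediate
16 | methyl bromoacetate | BrCC(=O)OC | starting material
17 | lithium enolate of 15 (O–Li on C6, C6=C7) | [Li+].C1/C(C)=C/C[C@H](O[Si](C)(C)C(C)(C)C)/C(C)=C\C([O-])=C\[C@@H]1OCc2ccc(OC)cc2 | intermediate (not isolated)
18 | methyl 3β-(TBS-oxy)-8β-(PMB-oxy)-6-oxo-13-norgermacra-1(10)E,4Z-dien-12-oate (3S,7R,8R; H-7α) | O=C1/C=C(/C)[C@@H](O[Si](C)(C)C(C)(C)C)C/C=C(\C)C[C@@H](OCc2ccc(OC)cc2)[C@H]1CC(=O)OC | intermediate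
19 | methyl 6α-hydroxy-3β-(TBS-oxy)-8β-(PMB-oxy)-13-norgermacra-1(10)E,4Z-dien-12-oate | O[C@@H]1/C=C(/C)[C@@H](O[Si](C)(C)C(C)(C)C)C/C=C(\C)C[C@@H](OCc2ccc(OC)cc2)[C@H]1CC(=O)OC | intermediate (not isolated)
20 | 3β-(TBS-oxy)-8β-(PMB-oxy)-13-norgermacra-1(10)E,4Z-dien-12,6α-olide (3S,6R,7R,8R; trans-fused lactone) | C1C(=O)O[C@@H]2/C=C(/C)[C@@H](O[Si](C)(C)C(C)(C)C)C/C=C(\C)C[C@@H](OCc3ccc(OC)cc3)[C@@H]12 | intermediate
21 | lithium enolate of lactone 20 | [Li+].C1=C([O-])O[C@@H]2/C=C(/C)[C@@H](O[Si](C)(C)C(C)(C)C)C/C=C(\C)C[C@@H](OCc3ccc(OC)cc3)[C@@H]12 | intermediate (not isolated)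
22 | 13-(dimethylamino)-3β-(TBS-oxy)-8β-(PMB-oxy)germacra-1(10)E,4Z-dien-12,6α-olide (C11 epimers) | CN(C)CC1C(=O)O[C@@H]2/C=C(/C)[C@@H](O[Si](C)(C)C(C)(C)C)C/C=C(\C)C[C@@H](OCc3ccc(OC)cc3)[C@@H]12 | intermediate
23 | N-methyl quaternary ammonium iodide of 22 | C[N+](C)(C)CC1C(=O)O[C@@H]2/C=C(/C)[C@@H](O[Si](C)(C)C(C)(C)C)C/C=C(\C)C[C@@H](OCc3ccc(OC)cc3)[C@@H]12.[I-] | intermediate (not isolated)
24 | 3β-(TBS-oxy)-8β-(PMB-oxy)germacra-1(10)E,4Z,11(13)-trien-12,6α-olide | C=C1C(=O)O[C@@H]2/C=C(/C)[C@@H](O[Si](C)(C)C(C)(C)C)C/C=C(\C)C[C@@H](OCc3ccc(OC)cc3)[C@@H]12 | intermediate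
25 | 8β-hydroxy-3β-(TBS-oxy)germacra-1(10)E,4Z,11(13)-trien-12,6α-olide | C=C1C(=O)O[C@@H]2/C=C(/C)[C@@H](O[Si](C)(C)C(C)(C)C)C/C=C(\C)C[C@@H](O)[C@@H]12 | intermediate
26 | tiglic acid [(E)-2-methylbut-2-enoic acid] | C/C=C(\C)C(=O)O | starting material
27 | tiglyl alcohol [(E)-2-methylbut-2-en-1-ol] | C/C=C(\C)CO | intermediate
28 | (2S,3S)-2,3-epoxy-2-methylbutan-1-ol | OC[C@]1(C)O[C@H]1C | intermediate
29 | (2R,3S)-2,3-epoxy-2-methylbutanoic acid (methyl groups cis) | O=C(O)[C@]1(C)O[C@H]1C | intermediate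
30 | (2R,3S)-2,3-epoxy-2-methylbutanoic 2,4,6-trichlorobenzoic anhydride | O=C(OC(=O)c1c(Cl)cc(Cl)cc1Cl)[C@]2(C)O[C@H]2C | intermediate (not isolated)
31 | 8β-[(2R,3S)-2,3-epoxy-2-methylbutanoyloxy]-3β-(TBS-oxy)germacra-1(10)E,4Z,11(13)-trien-12,6α-olide | C=C1C(=O)O[C@@H]2/C=C(/C)[C@@H](O[Si](C)(C)C(C)(C)C)C/C=C(\C)C[C@@H](OC(=O)[C@]3(C)O[C@H]3C)[C@@H]12 | intermediate
32 | 8β-[(2R,3S)-2,3-epoxy-2-methylbutanoyloxy]-3β-hydroxygermacra-1(10)E,4Z,11(13)-trien-12,6α-olide | C=C1C(=O)O[C@@H]2/C=C(/C)[C@@H](O)C/C=C(\C)C[C@@H](OC(=O)[C@]3(C)O[C@H]3C)[C@@H]12 | intermediate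
33 | (R)-2-methylbutanoic acid | CC[C@@H](C)C(=O)O | intermediate
34 | 3β-[(2R)-2-methylbutanoyloxy]-8β-[(2R,3S)-2,3-epoxy-2-methylbutanoyloxy]germacra-1(10)E,4Z,11(13)-trien-12,6α-olide | C=C1C(=O)O[C@@H]2/C=C(/C)[C@@H](OC(=O)[C@H](C)CC)C/C=C(\C)C[C@@H](OC(=O)[C@]3(C)O[C@H]3C)[C@@H]12 | intermediate
35 | CNP0265335.3 | C=C1C(=O)O[C@@H]2/C=C(/C)[C@@H](OC(=O)[C@H](C)CC)C[C@H]3O[C@]3(C)C[C@@H](OC(=O)[C@]3(C)O[C@H]3C)[C@@H]12 | target

## Step count and risks

Total step count: 22. Longest linear sequence: 17 steps (steps 1–5, 7–14, 18, 19, 21, 22, from carvone 1 to 35).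

The three steps most likely to fail:

**Step 10 (C7 alkylation).** The lithium enolate may expel the C8 alkoxide by β-elimination, or the electrophile may enter on the other enolate face and give the C7 epimer. The fallback sets out from carbinol 12 and comes back at keto ester 18. Enolate 14 of the key step is not protonated but silylated in the flask (Me3SiCl, Et3N, −78 °C) to the trimethylsilyl enol ether F1. A Mukaiyama aldol addition of F1 to methyl glyoxylate (BF3·OEt2, CH2Cl2, −78 °C) gives the aldol adduct F2 without any basic enolate. Dehydration with the inner salt methyl N-(triethylammoniosulfonyl)carbamate (benzene, 50 °C) gives the alkylidene keto ester F3. Conjugate reduction of its doubly activated C7=C11 bond with [(Ph3P)CuH]6 and cold protonation then lead to 18. Here hydrogen, not carbon, is delivered to the accessible face of C7, so the sense of induction is reversed and no long-lived lithium β-alkoxy enolate is needed.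

**Step 11 (C6 reduction and lactonization).** Hydride may be delivered to the other carbonyl face of the flexible ten-membered ring, giving the 6β-alcohol and hence the cis-lactone series. The fallback sets out from keto ester 18 and returns at lactone 20. The same Luche reduction, worked up without acid, would then give the 6β-hydroxy ester F4. Saponification (LiOH, THF/H2O) gives the 6β-hydroxy acid F5. A Mitsunobu lactonization (PPh3, DIAD, toluene, 0 °C) activates the allylic C6 hydroxyl and lets the carboxylate displace it with inversion, which gives the 12,6α-olide 20.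

**Step 22 (final epoxidation).** The peracid may show poor facial selectivity on the conformationally mobile ring, or acid may open the new oxirane transannularly.

Further compounds
F1 | step 10 | trimethylsilyl enol ether of 15 (C6–OSiMe3, C6=C7) | C1/C(C)=C/C[C@H](O[Si](C)(C)C(C)(C)C)/C(C)=C\C(O[Si](C)(C)C)=C\[C@@H]1OCc2ccc(OC)cc2
F2 | step 10 | methyl 11-hydroxy-3β-(TBS-oxy)-8β-(PMB-oxy)-6-oxo-13-norgermacra-1(10)E,4Z-dien-12-oate (mixture at C7 and C11) | O=C1/C=C(/C)[C@@H](O[Si](C)(C)C(C)(C)C)C/C=C(\C)C[C@@H](OCc2ccc(OC)cc2)C1C(O)C(=O)OC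
F3 | step 10 | methyl 3β-(TBS-oxy)-8β-(PMB-oxy)-6-oxo-13-norgermacra-1(10)E,4Z,7(11)-trien-12-oate (C7=C11 geometry not fixed) | O=C1/C=C(/C)[C@@H](O[Si](C)(C)C(C)(C)C)C/C=C(\C)C[C@@H](OCc2ccc(OC)cc2)C1=CC(=O)OC
F4 | step 11 | methyl 6β-hydroxy-3β-(TBS-oxy)-8β-(PMB-oxy)-13-norgermacra-1(10)E,4Z-dien-12-oate | O[C@H]1/C=C(/C)[C@@H](O[Si](C)(C)C(C)(C)C)C/C=C(\C)C[C@@H](OCc2ccc(OC)cc2)[C@H]1CC(=O)OC
F5 | step 11 | 6β-hydroxy-3β-(TBS-oxy)-8β-(PMB-oxy)-13-norgermacra-1(10)E,4Z-dien-12-oic acid | O[C@H]1/C=C(/C)[C@@H](O[Si](C)(C)C(C)(C)C)C/C=C(\C)C[C@@H](OCc2ccc(OC)cc2)[C@H]1CC(=O)O
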